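Numbering: ring A is C1(CO2Me)=C2–C3–C4–C9–C10(CHO), ring B is C4–C5(Me, side chain)–C6(Cl)–C7–C8(OH)–C9(Me); β is the face of the C9 methyl group.
Enabling feature: in ring A the 2-substituted acrylate C1(CO2Me)=C2 is bonded through C1 to C10, whose formyl group can stand as a nitromethyl group. This is the retron of a Rauhut–Currier reaction between a but-2-enoate arm on C4 and a nitrovinyl group on C9.
Cuts, in retrosynthetic order: C10 CHO from CH2NO2 (Nef); C1–C10 (ring A); C1=C2 of the arm (Wittig) and C10=CHNO2 (Henry); C6–H/Cl (from a C6 ketone through its chloroalkene); C8–O (from the C7=C8 enone); C5–side chain and C5–Me (enolate alkylations); C4–vinyl (conjugate addition to a cyclohexadienone); ring B (Robinson annulation).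
Forward: ring B is made first as a 4,4-disubstituted cyclohexadienone (C6 carbonyl, C9 quaternary), then substituted at C4, C5, C8 and C6; ring A is closed last.
Stereochemistry: C4 (and with it C9) from the (R)-BINAP/rhodium desymmetrisation; C5 from two alkylations anti to the C4 vinyl group; C8 from axial conjugate borylation trans to C4; C6 from axial hydrogen delivery to a chloro-substituted radical; C10 in the ring closure (equatorial).

Key step: step 20

Remark: the sense of induction of (R)-BINAP is assigned by analogy with simple cyclohexenones (the antipodal ligand would be taken if it proved opposite). Abbreviations: side chain = (2E)-4-methyl-4-(triethylsilyloxy)pent-2-en-1-yl on C5, PMB = 4-methoxybenzyl, TES = triethylsilyl, pin = pinacolato, α = face opposite to β.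

Step 1
Reactants: 1 2-methylpropane-1,3-diol
Product: 2 3-[(4-methoxybenzyl)oxy]-2-methylpropan-1-ol (racemic)
Conditions: NaH (1.0 equiv), THF, 0 °C; 4-methoxybenzyl chloride, Bu4NI (cat.), rt
Reagents that add atoms: 4-methoxybenzyl chloride, COc1ccc(CCl)cc1
Why: Williamson monoetherification of the symmetrical diol through its monosodium alkoxide should give the mono-PMB ether; the methyl-bearing carbon is not yet a controlled stereocentre.

Step 2
Reactants: 2 3-[(4-methoxybenzyl)oxy]-2-methylpropan-1-ol
Product: 3 3-[(4-methoxybenzyl)oxy]-2-methylpropanal (racemic)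
Conditions: Dess–Martin periodinane, NaHCO3, CH2Cl2, 0 °C to rt
Reagents that add atoms: none
Why: Dess–Martin oxidation of the primary alcohol should give the aldehyde under buffered conditions, and any racemisation is irrelevant.

Step 3
Reactants: 3 3-[(4-methoxybenzyl)oxy]-2-methylpropanal; 4 but-3-en-2-one
Product: 7 4-{[(4-methoxybenzyl)oxy]methyl}-4-methylcyclohex-2-en-1-one, via pyrrolidine enamine 5 (not isolated), via keto aldehyde 6 (not isolated)
Conditions: pyrrolidine, benzene, reflux (water removal); 4, rt; then AcOH, NaOAc, H2O, reflux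
Reagents that add atoms: none
Why: Stork enamine Michael addition followed by hydrolysis and intramolecular aldol condensation (Robinson annulation) should assemble the six carbons of ring B as a cyclohexenone whose quaternary carbon is the future C9 (racemic at this stage).

Step 4
Reactants: 7 4-{[(4-methoxybenzyl)oxy]methyl}-4-methylcyclohex-2-en-1-one
Product: 9 4-{[(4-methoxybenzyl)oxy]methyl}-4-methylcyclohexa-2,5-dien-1-one, via silyl dienol ether 8 (not isolated)
Conditions: LiN(i-Pr)2, THF, −78 °C; Me3SiCl; then Pd(OAc)2 (1 equiv), MeCN, rt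
Reagents that add atoms: none
Why: Saegusa–Ito dehydrogenation, in which the kinetic cross-conjugated silyl dienol ether is oxidised by divalent palladium, should give an achiral cyclohexadienone whose two enone arms are enantiotopic.

Step 5
Reactants: 9 4-{[(4-methoxybenzyl)oxy]methyl}-4-methylcyclohexa-2,5-dien-1-one
Product: 10 (4S,5R)-5-ethenyl-4-{[(4-methoxybenzyl)oxy]methyl}-4-methylcyclohex-2-en-1-one (C4β-vinyl; C9β-Me; C9α-CH2OPMB)
Conditions: potassium vinyltrifluoroborate, [Rh(OH)(cod)]2 (cat.), (R)-BINAP, dioxane/H2O, 60 °C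
Reagents that add atoms: potassium vinyltrifluoroborate, C=C[B-](F)(F)F.[K+]
Why: rhodium-catalysed asymmetric conjugate alkenylation (Hayashi–Miyaura type) desymmetrises the dienone, the (R)-BINAP–rhodium vinyl species selecting the enone face and so setting C4, while the preference for insertion anti to the bulkier CH2OPMB group directs the reaction to the enone arm that places vinyl cis to the C9 methyl group and thereby fixes C9.

Step 6
Reactants: 10 (4S,5R)-5-ethenyl-4-{[(4-methoxybenzyl)oxy]methyl}-4-methylcyclohex-2-en-1-one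
Product: 11 C5-methylated enone (both C5 epimers)
Conditions: LiN(i-Pr)2, THF, −78 °C; MeI, −78 to −20 °C
Reagents that add atoms: iodomethane, CI
Why: kinetic deprotonation of the enone at the saturated α′ carbon (C5) and SN2 methylation of the lithium enolate; the configuration of the new methine is of no consequence because it is planarised again in step 9.

Step 7
Reactants: 12 2-methylbut-3-en-2-ol; 13 (E)-1,4-dibromobut-2-ene
Product: 14 (E)-5-bromo-2-methylpent-3-en-2-ol
Conditions: second-generation Hoveyda–Grubbs catalyst (cat.), CH2Cl2, 40 °C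
Reagents that add atoms: none
Why: olefin cross-metathesis between the tertiary allylic alcohol and the symmetrical allylic dibromide should give the (E)-alkene under thermodynamic control.

Step 8
Reactants: 14 (E)-5-bromo-2-methylpent-3-en-2-ol
Product: 15 (E)-[(5-bromo-2-methylpent-3-en-2-yl)oxy]triethylsilane
Conditions: Et3SiOTf, 2,6-lutidine, CH2Cl2, −78 °C
Reagents that add atoms: triethylsilyl trifluoromethanesulfonate, CC[Si](CC)(CC)OS(=O)(=O)C(F)(F)F
Why: silyl ether formation at the tertiary alcohol with a silyl triflate and a hindered base masks the hydroxyl for the enolate chemistry.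

Step 9
Reactants: 11 C5-methylated enone; 15 (E)-[(5-bromo-2-methylpent-3-en-2-yl)oxy]triethylsilane
Product: 16 ring-B enone (C6=O; C7=C8; C4β-vinyl; C5β-Me; C5α-side chain; C9β-Me; C9α-CH2OPMB)
Conditions: LiN(i-Pr)2, THF/DMPU, −78 °C; 15, −78 to 0 °C
Reagents that add atoms: none
Why: alkylation of the tetrasubstituted cross-conjugated lithium enolate with the allylic bromide should occur anti to the adjacent C4 vinyl group (the usual outcome for α-methyl cyclohexenone enolates flanked by a β′ substituent, as in 6-methylcarvone), so the side chain enters α and the methyl group ends up β at quaternary C5.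

Step 10
Reactants: 16 ring-B enone
Product: 17 C8α-boronate ketone (C8α-Bpin; C7 saturated)
Conditions: B2pin2, CuCl (cat.), NaOt-Bu (cat.), DPEphos (cat.), MeOH, THF, rt
Reagents that add atoms: bis(pinacolato)diboron, CC1(C)OB(OC1(C)C)B1OC(C)(C)C(C)(C)O1
Why: copper-catalysed conjugate borylation of the enone, in which the boryl–copper species adds to C8 along the axial trajectory anti to the axial C9 methyl group and trans to the C4 vinyl group (the 3,5-trans rule of cyclohexenones), should place boron α at C8 while unactivated alkenes stay untouched.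

Step 11
Reactants: 17 C8α-boronate ketone
Product: 19 keto diol (C8α-OH; C4β-CH2CH2OH), via bis-boron adduct 18 (not isolated)
Conditions: catecholborane, RhCl(PPh3)3 (cat.), THF, rt; then NaBO3·4H2O, THF/H2O, rt
Reagents that add atoms: sodium perborate tetrahydrate, [Na+].[O-]OB=O
Why: rhodium-catalysed hydroboration with catecholborane is chemoselective for the terminal vinyl group over the ketone and the disubstituted alkene and is anti-Markovnikov, and perborate oxidation turns both C–B bonds into C–O bonds with retention, so the C8 hydroxyl is α.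

Step 12
Reactants: 19 keto diol
Product: 20 bis-TES keto ether (C8α-OTES; C4β-CH2CH2OTES)
Conditions: Et3SiOTf (2.5 equiv), 2,6-lutidine, CH2Cl2, −78 to −20 °C
Reagents that add atoms: triethylsilyl trifluoromethanesulfonate, CC[Si](CC)(CC)OS(=O)(=O)C(F)(F)F
Why: silyl ether formation at the primary and the hindered secondary alcohol with the silyl triflate, with no change at any stereocentre.

Step 13
Reactants: 20 bis-TES keto ether
Product: 21 C6 enol triflate (C6=C7)
Conditions: KN(SiMe3)2, THF, −78 °C; PhNTf2, −78 to 0 °C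
Reagents that add atoms: N-phenylbis(trifluoromethanesulfonimide), O=S(=O)(N(c1ccccc1)S(=O)(=O)C(F)(F)F)C(F)(F)F
Why: the ketone can enolise only toward C7 because C5 is quaternary, and O-sulfonylation of the potassium enolate at low temperature should give the enol triflate before β-elimination of the C8 silyloxy group can intervene.

Step 14
Reactants: 21 C6 enol triflate
Product: 22 C6 alkenyl chloride (C6=C7)
Conditions: Ni(cod)2 (cat.), LiCl, DMA/THF, rt
Reagents that add atoms: lithium chloride, [Li+].[Cl-]
Why: nickel-catalysed halogen exchange of an enol triflate (oxidative addition to zerovalent nickel, triflate/chloride exchange, C–Cl reductive elimination) should give the alkenyl chloride with the double bond held at C6=C7.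

Step 15
Reactants: 22 C6 alkenyl chloride
Product: 23 C6β-chloride (C6β-Cl equatorial; C7 saturated)
Conditions: Mn(dpm)3 (cat.), PhSiH3, t-BuOOH, i-PrOH, rt
Reagents that add atoms: none
Why: metal-hydride hydrogen-atom-transfer hydrogenation of the kind that retains the halogen of haloalkenes and is slow for 1,2-disubstituted alkenes adds H• to C7 to give the α-chloro radical at C6, and the second hydrogen is delivered axially on the α face, anti to the axial C5 methyl group, so that chlorine becomes equatorial (β), which is also the more stable epimer because an axial chloride would be 1,3-diaxial to the C8 silyloxy group.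

Step 16
Reactants: 23 C6β-chloride
Product: 24 C10 primary alcohol (C9α-CH2OH)
Conditions: DDQ, CH2Cl2/pH 7 buffer, 0 °C
Reagents that add atoms: none
Why: oxidative cleavage of the PMB ether by DDQ (oxidation at the electron-rich benzylic position and hydrolysis of the oxocarbenium ion) should free only the C10 hydroxyl, silyl ethers and alkenes being inert under buffered conditions.

Step 17
Reactants: 24 C10 primary alcohol
Product: 25 C10 aldehyde (C9α-CHO)
Conditions: Dess–Martin periodinane, NaHCO3, CH2Cl2, rt
Reagents that add atoms: none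
Why: Dess–Martin oxidation of the neopentyl primary alcohol should give the non-enolisable aldehyde on quaternary C9.

Step 18
Reactants: 25 C10 aldehyde; 26 nitromethane
Product: 28 (E)-nitroalkene (C9α-CH=CHNO2), via β-nitro alcohol 27 (not isolated)
Conditions: 26 (excess), 1,1,3,3-tetramethylguanidine (cat.), 0 °C to rt; then MsCl, Et3N, CH2Cl2, 0 °C
Reagents that add atoms: none
Why: Henry (nitro-aldol) addition of nitromethane, then mesylation and E1cB elimination of the β-nitro alcohol, should give the conjugated (E)-nitroalkene, which is installed before the enoate so that nitronate cannot add to an acrylate.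

Step 19
Reactants: 28 (E)-nitroalkene; 29 methyl (triphenylphosphoranylidene)acetate
Product: 31 enoate nitroalkene (C4β-(E)-CH2CH=CHCO2Me; C9α-(E)-CH=CHNO2), via arm aldehyde 30 (not isolated)
Conditions: (COCl)2, DMSO, CH2Cl2, −78 to −40 °C; Et3N; then 29, −78 °C to rt
Reagents that add atoms: none
Why: under Swern conditions a primary triethylsilyl ether is cleaved and oxidised directly to the aldehyde while the secondary and tertiary silyl ethers survive, and Wittig olefination with the stabilised ylide gives the (E)-enoate; the nitroalkene should be spared because its β-carbon C10 is neopentyl and because the free alcohol that could add to it is never formed.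

Step 20
Reactants: 31 enoate nitroalkene
Product: 32 nitromethyl trans-decalin (C1=C2 enoate; C10β-CH2NO2)
Conditions: PMe3 (0.3 equiv), t-AmOH, rt to 40 °C
Reagents that add atoms: none
Why: PMe3 adds reversibly to C2 of the (E)-enoate to give a phosphonium ester enolate whose C1 attacks C10 of the nitroalkene, after which proton transfer from C1 to the nitronate and β-elimination of PMe3 restore the C1=C2 double bond and release the catalyst. The closest known reaction type is the phosphine-catalysed intramolecular Rauhut–Currier (vinylogous Morita–Baylis–Hillman) cycloisomerisation of tethered bis-acceptors, used here in the crossed sense with the ester as donor and the nitroalkene as acceptor. Ring A closes in the 6-exo-trig mode, the nitroalkene C=C being exocyclic to the new ring. The new stereocentre C10 is controlled by a chair-like transition state on the preformed ring B: the arms on C4 and C9 are trans-diequatorial, which enforces the trans ring fusion, and the nitromethyl group takes the equatorial (β) position because the axial alternative would be syn-axial to the C8 silyloxy group. The step needs the polarity enoate = donor and nitroalkene = acceptor; this should be secured because C10 is attached to quaternary C9 and shielded from the phosphine whereas C2 carries only a CH2 group, and because any phosphine–nitroalkene adduct can only revert while the enolate is trapped irreversibly by the far more electrophilic nitroalkene.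

Step 21
Reactants: 32 nitromethyl trans-decalin
Product: 34 bis-TES aldehyde (C10β-CHO), via sodium nitronate 33 (not isolated)
Conditions: NaOMe, MeOH, 0 °C; then TiCl3 (aq.), NH4OAc, pH 5–6, rt
Reagents that add atoms: water, O
Why: Nef reaction in its reductive titanium trichloride variant, in which the nitronate is reduced to the imine and hydrolysed at buffered pH to the aldehyde; C10 is not touched and the equatorial formyl group is in any case the thermodynamically preferred epimer.

Step 22
Reactants: 34 bis-TES aldehyde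
Product: 35 CNP0167913.1 (target)
Conditions: HF·pyridine, pyridine, THF, 0 °C to rt
Reagents that add atoms: none
Why: fluoride-induced cleavage of the secondary and the tertiary triethylsilyl ethers under buffered, mildly acidic conditions, which leave the enolisable aldehyde, the enoate and the neopentyl chloride alone, should give the target.

Compound list
1 | 2-methylpropane-1,3-diol | CC(CO)CO | starting material
2 | 3-[(4-methoxybenzyl)oxy]-2-methylpropan-1-ol (racemic) | COc1ccc(COCC(C)CO)cc1 | intermediate
3 | 3-[(4-methoxybenzyl)oxy]-2-methylpropanal (racemic) | COc1ccc(COCC(C)C=O)cc1 | intermediate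
4 | but-3-en-2-one (methyl vinyl ketone) | CC(=O)C=C | starting material
5 | 1-{3-[(4-methoxybenzyl)oxy]-2-methylprop-1-en-1-yl}pyrrolidine (enamine of 3) | COc1ccc(COCC(C)=CN2CCCC2)cc1 | intermediate
6 | 2-{[(4-methoxybenzyl)oxy]methyl}-2-methyl-5-oxohexanal | COc1ccc(COCC(C)(C=O)CCC(C)=O)cc1 | intermediate
7 | 4-{[(4-methoxybenzyl)oxy]methyl}-4-methylcyclohex-2-en-1-one (racemic) | COc1ccc(COCC2(C)CCC(=O)C=C2)cc1 | intermediate
8 | [(4-{[(4-methoxybenzyl)oxy]methyl}-4-methylcyclohexa-1,5-dien-1-yl)oxy]trimethylsilane | COc1ccc(COCC2(C)CC=C(O[Si](C)(C)C)C=C2)cc1 | intermediate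
9 | 4-{[(4-methoxybenzyl)oxy]methyl}-4-methylcyclohexa-2,5-dien-1-one (achiral) | COc1ccc(COCC2(C)C=CC(=O)C=C2)cc1 | intermediate
10 | (4S,5R)-5-ethenyl-4-{[(4-methoxybenzyl)oxy]methyl}-4-methylcyclohex-2-en-1-one; ring B with C6=O, C7=C8, C4β-vinyl, C9β-Me, C9α-CH2OPMB | C=C[C@H]1CC(=O)C=C[C@]1(C)COCc1ccc(OC)cc1 | intermediate
11 | 10 carrying a methyl group on C5 (both C5 epimers, the centre is unspecified in the SMILES) | C=C[C@H]1C(C)C(=O)C=C[C@]1(C)COCc1ccc(OC)cc1 | intermediate
12 | 2-methylbut-3-en-2-ol | CC(C)(O)C=C | starting material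
13 | (E)-1,4-dibromobut-2-ene | BrC/C=C/CBr | starting material
14 | (E)-5-bromo-2-methylpent-3-en-2-ol | CC(C)(O)/C=C/CBr | intermediate
15 | (E)-[(5-bromo-2-methylpent-3-en-2-yl)oxy]triethylsilane | CC[Si](CC)(CC)OC(C)(C)/C=C/CBr | intermediate
16 | ring-B enone: C6 ketone, C7=C8, C4β-vinyl, C5β-Me, C5α-side chain, C9β-Me, C9α-CH2OPMB | C=C[C@H]1[C@](C)(C/C=C/C(C)(C)O[Si](CC)(CC)CC)C(=O)C=C[C@]1(C)COCc1ccc(OC)cc1 | intermediate
17 | 16 with C7–C8 saturated and a pinacol boronate α on C8 | C=C[C@H]1[C@](C)(C/C=C/C(C)(C)O[Si](CC)(CC)CC)C(=O)C[C@H](B2OC(C)(C)C(C)(C)O2)[C@]1(C)COCc1ccc(OC)cc1 | intermediate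
18 | 17 with the vinyl group converted into CH2CH2–B(catecholato) | C(C[C@H]1[C@](C)(C/C=C/C(C)(C)O[Si](CC)(CC)CC)C(=O)C[C@H](B2OC(C)(C)C(C)(C)O2)[C@]1(C)COCc1ccc(OC)cc1)B1Oc2ccccc2O1 | intermediate
19 | keto diol: C6 ketone, C8α-OH, C4β-CH2CH2OH, C5β-Me, C5α-side chain, C9β-Me, C9α-CH2OPMB | OCC[C@H]1[C@](C)(C/C=C/C(C)(C)O[Si](CC)(CC)CC)C(=O)C[C@H](O)[C@]1(C)COCc1ccc(OC)cc1 | intermediate
20 | bis(triethylsilyl) ether of 19 (C8α-OTES, C4β-CH2CH2OTES) | CC[Si](CC)(CC)OCC[C@H]1[C@](C)(C/C=C/C(C)(C)O[Si](CC)(CC)CC)C(=O)C[C@H](O[Si](CC)(CC)CC)[C@]1(C)COCc1ccc(OC)cc1 | intermediate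
21 | enol triflate of 20: C6(OTf)=C7 | CC[Si](CC)(CC)OCC[C@H]1[C@](C)(C/C=C/C(C)(C)O[Si](CC)(CC)CC)C(OS(=O)(=O)C(F)(F)F)=C[C@H](O[Si](CC)(CC)CC)[C@]1(C)COCc1ccc(OC)cc1 | intermediate
22 | alkenyl chloride: C6(Cl)=C7, otherwise as 21 | CC[Si](CC)(CC)OCC[C@H]1[C@](C)(C/C=C/C(C)(C)O[Si](CC)(CC)CC)C(Cl)=C[C@H](O[Si](CC)(CC)CC)[C@]1(C)COCc1ccc(OC)cc1 | intermediate
23 | fully substituted ring B: C4β-CH2CH2OTES, C5β-Me, C5α-side chain, C6β-Cl (equatorial), C8α-OTES, C9β-Me, C9α-CH2OPMB | CC[Si](CC)(CC)OCC[C@H]1[C@](C)(C/C=C/C(C)(C)O[Si](CC)(CC)CC)[C@@H](Cl)C[C@H](O[Si](CC)(CC)CC)[C@]1(C)COCc1ccc(OC)cc1 | intermediate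
24 | 23 with free C10 hydroxyl (C9α-CH2OH) | CC[Si](CC)(CC)OCC[C@H]1[C@](C)(C/C=C/C(C)(C)O[Si](CC)(CC)CC)[C@@H](Cl)C[C@H](O[Si](CC)(CC)CC)[C@]1(C)CO | intermediate
25 | C10 aldehyde (C9α-CHO) | CC[Si](CC)(CC)OCC[C@H]1[C@](C)(C/C=C/C(C)(C)O[Si](CC)(CC)CC)[C@@H](Cl)C[C@H](O[Si](CC)(CC)CC)[C@]1(C)C=O | intermediate
26 | nitromethane | C[N+](=O)[O-] | starting material
27 | β-nitro alcohol: C9α-CH(OH)CH2NO2 (either carbinol epimer) | CC[Si](CC)(CC)OCC[C@H]1[C@](C)(C/C=C/C(C)(C)O[Si](CC)(CC)CC)[C@@H](Cl)C[C@H](O[Si](CC)(CC)CC)[C@]1(C)C(O)C[N+](=O)[O-] | intermediate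
28 | nitroalkene: C9α-(E)-CH=CHNO2, C4β-CH2CH2OTES | CC[Si](CC)(CC)OCC[C@H]1[C@](C)(C/C=C/C(C)(C)O[Si](CC)(CC)CC)[C@@H](Cl)C[C@H](O[Si](CC)(CC)CC)[C@]1(C)/C=C/[N+](=O)[O-] | intermediate
29 | methyl (triphenylphosphoranylidene)acetate | COC(=O)C=P(c1ccccc1)(c1ccccc1)c1ccccc1 | starting material
30 | arm aldehyde: C4β-CH2CHO, C9α-(E)-CH=CHNO2 | O=CC[C@H]1[C@](C)(C/C=C/C(C)(C)O[Si](CC)(CC)CC)[C@@H](Cl)C[C@H](O[Si](CC)(CC)CC)[C@]1(C)/C=C/[N+](=O)[O-] | intermediate
31 | key-step precursor: C4β-(E)-CH2CH=CHCO2Me, C5β-Me, C5α-side chain, C6β-Cl, C8α-OTES, C9β-Me, C9α-(E)-CH=CHNO2 | COC(=O)/C=C/C[C@H]1[C@](C)(C/C=C/C(C)(C)O[Si](CC)(CC)CC)[C@@H](Cl)C[C@H](O[Si](CC)(CC)CC)[C@]1(C)/C=C/[N+](=O)[O-] | intermediate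
32 | key-step product: trans-decalin with C1(CO2Me)=C2, C10β-CH2NO2 (equatorial), C8α-OTES, tertiary OTES | COC(=O)C1=CC[C@H]2[C@](C)(C/C=C/C(C)(C)O[Si](CC)(CC)CC)[C@@H](Cl)C[C@H](O[Si](CC)(CC)CC)[C@]2(C)[C@H]1C[N+](=O)[O-] | intermediate
33 | sodium nitronate of 32 | COC(=O)C1=CC[C@H]2[C@](C)(C/C=C/C(C)(C)O[Si](CC)(CC)CC)[C@@H](Cl)C[C@H](O[Si](CC)(CC)CC)[C@]2(C)[C@H]1C=[N+]([O-])[O-].[Na+] | intermediate
34 | bis(triethylsilyl) ether of the target (C10β-CHO) | COC(=O)C1=CC[C@H]2[C@](C)(C/C=C/C(C)(C)O[Si](CC)(CC)CC)[C@@H](Cl)C[C@H](O[Si](CC)(CC)CC)[C@]2(C)[C@H]1C=O | intermediate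
35 | CNP0167913.1 | COC(=O)C1=CC[C@H]2[C@](C)(C/C=C/C(C)(C)O)[C@@H](Cl)C[C@H](O)[C@]2(C)[C@H]1C=O | target

Total step count: 22. Longest linear sequence: 20 steps (steps 1–6 and 9–22; steps 7 and 8 make the side-chain bromide).

Steps most likely to fail

1. Step 20. The phosphine may engage the nitroalkene first, or start its oligomerisation, so that the ester enolate is never formed; the final proton transfer and elimination may also stall at the phosphonium stage. The fallback replaces catalysis by a stoichiometric thiolate-mediated Michael–Michael sequence followed by sulfoxide elimination. It sets out from 31: PhSLi in THF (−78 to 0 °C) adds to C2 of the enoate (addition to the nitroalkene is reversible), and the ester enolate is trapped by 6-exo Michael closure onto C10 to give the 2-phenylsulfanyl nitromethyl decalin F1. NaIO4 in MeOH/H2O oxidises this to the sulfoxide F2. Warming in toluene (90 °C) eliminates the sulfoxide toward the acidic C1–H and comes back to the route at 32.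

2. Step 15. Hydrogen-atom transfer to the hindered chloroalkene may be slow, so that the side-chain alkene is reduced competitively, or the chloro-substituted radical may lose chlorine. The fallback reaches the same chloride by radical mono-reduction of a geminal dichloride, which exposes no alkene to a metal hydride. It sets out from 20: N2H4·H2O in EtOH (70 °C) gives the C6 hydrazone F3, and CuCl2/Et3N in MeOH converts it into the 6,6-dichloride F4. Bu3SnH (1 equiv) with AIBN in benzene (80 °C) removes one chlorine, the C6 radical again taking hydrogen on the α face, and comes back to the route at 23.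

3. Step 14. Oxidative addition at the enol triflate next to quaternary C5 may be slow, and the alkenylnickel species may be protonated instead of undergoing C–Cl reductive elimination. The fallback is stannylation followed by chlorodestannylation. It sets out from 21: Me3SnSnMe3, Pd(PPh3)4 (cat.) and LiCl in THF (60 °C, Stille-type coupling) give the C6 trimethylstannyl alkene F5, and CuCl2 in THF at rt replaces tin by chlorine at the same carbon, coming back to the route at 22.

Further compounds
F1 | step 20 | 2-phenylsulfanyl nitromethyl decalin (ring A saturated, C1 and C2 unspecified) | COC(=O)C1C(Sc2ccccc2)C[C@H]2[C@](C)(C/C=C/C(C)(C)O[Si](CC)(CC)CC)[C@@H](Cl)C[C@H](O[Si](CC)(CC)CC)[C@]2(C)[C@H]1C[N+](=O)[O-]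
F2 | step 20 | sulfoxide of F1 | COC(=O)C1C(S(=O)c2ccccc2)C[C@H]2[C@](C)(C/C=C/C(C)(C)O[Si](CC)(CC)CC)[C@@H](Cl)C[C@H](O[Si](CC)(CC)CC)[C@]2(C)[C@H]1C[N+](=O)[O-]
F3 | step 15 | C6 hydrazone of 20 | CC[Si](CC)(CC)OCC[C@H]1[C@](C)(C/C=C/C(C)(C)O[Si](CC)(CC)CC)C(=NN)C[C@H](O[Si](CC)(CC)CC)[C@]1(C)COCc1ccc(OC)cc1
F4 | step 15 | 6,6-dichloride | CC[Si](CC)(CC)OCC[C@H]1[C@](C)(C/C=C/C(C)(C)O[Si](CC)(CC)CC)C(Cl)(Cl)C[C@H](O[Si](CC)(CC)CC)[C@]1(C)COCc1ccc(OC)cc1
F5 | step 14 | C6 trimethylstannyl alkene (C6=C7) | CC[Si](CC)(CC)OCC[C@H]1[C@](C)(C/C=C/C(C)(C)O[Si](CC)(CC)CC)C([Sn](C)(C)C)=C[C@H](O[Si](CC)(CC)CC)[C@]1(C)COCc1ccc(OC)cc1
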